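Flavan numbering: the upper unit carries the 4-hydroxyphenyl group, the lower unit the catechol ring E. Both pyran rings are disconnected at C4–C4a, where C4a is the ring-A carbon ortho to O1 and para to the 7-oxygen; each heterocycle thus becomes the hydroarylation product of an aryl propargyl ether of 3-benzyloxyphenol. The key step, a double gold-catalysed 6-endo-dig hydroarylation, closes the lower pyran ring (C4–C4a) and the upper one in one operation from a diyne built on ring E, whose two C2 stereocentres come from copper-catalysed propargylic etherification. Double hydroboration then relays them to both C3 and to upper C4; hydrogenolysis frees the phenols.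

Key step: step 7

Remark: the copper–pybox catalyst is assumed to give the (S)-ether 6 with the (R,R)-ligand; if the sense proves the reverse, the (S,S)-ligand is used in steps 2 and 6 alike, since both C2 centres need the same spatial arrangement (their descriptors differ only through priority changes).

Step 1
Reactants: 1 4-(benzyloxy)benzaldehyde; 2 ethynylmagnesium bromide
Product: 4 rac-1-[4-(benzyloxy)phenyl]prop-2-yn-1-yl acetate, via bromomagnesium propargylic alkoxide 3 (not isolated)
Conditions: THF, 0 °C; then Ac2O, 0 °C to rt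
Reagents that add atoms: acetic anhydride, CC(=O)OC(C)=O
Why: Grignard 1,2-addition of the acetylide to the aldehyde and O-acetylation of the magnesium alkoxide in the same flask; the carbinol centre is left racemic on purpose because step 2 is stereoconvergent.

Step 2
Reactants: 4 rac-1-[4-(benzyloxy)phenyl]prop-2-yn-1-yl acetate; 5 3-(benzyloxy)phenol
Product: 6 (S)-1-(benzyloxy)-3-({1-[4-(benzyloxy)phenyl]prop-2-yn-1-yl}oxy)benzene
Conditions: CuOTf·0.5C6H6 (5 mol %), (R,R)-Ph-pybox (10 mol %), i-Pr2NEt, PhCF3, 0 °C
Reagents that add atoms: none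
Why: Copper-catalysed enantioselective propargylic etherification: the copper acetylide of 4 loses acetate to a planar copper allenylidene, and the phenol oxygen adds to its γ-carbon inside the chiral pybox pocket, which sets C2 of the upper unit from racemic 4.

Step 3
Reactants: 7 3,4-bis(benzyloxy)benzaldehyde
Product: 8 4,5-bis(benzyloxy)-2-bromobenzaldehyde
Conditions: Br2, NaOAc, AcOH, rt
Reagents that add atoms: bromine, BrBr
Why: Electrophilic aromatic bromination at the position para to the 3-benzyloxy group and ortho to the formyl group, the most activated one as in veratraldehyde; sodium acetate buffers the HBr so that the benzyl ethers survive.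

Step 4
Reactants: 6 (S)-aryl propargyl ether; 8 4,5-bis(benzyloxy)-2-bromobenzaldehyde
Product: 9 4,5-bis(benzyloxy)-2-{(3R)-3-[3-(benzyloxy)phenoxy]-3-[4-(benzyloxy)phenyl]prop-1-yn-1-yl}benzaldehyde
Conditions: PdCl2(PPh3)2 (3 mol %), CuI (3 mol %), Et3N, THF, 60 °C
Reagents that add atoms: none
Why: Sonogashira coupling; the ortho-formyl group eases oxidative addition of zerovalent palladium into the C–Br bond, and the propargylic stereocentre is untouched because only the alkyne C–H bond reacts (the descriptor changes from S to R by priority only).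

Step 5
Reactants: 9 ortho-alkynyl benzaldehyde; 2 ethynylmagnesium bromide
Product: 11 1-(4,5-bis(benzyloxy)-2-{(3R)-3-[3-(benzyloxy)phenoxy]-3-[4-(benzyloxy)phenyl]prop-1-yn-1-yl}phenyl)prop-2-yn-1-yl acetate (both epimers at the acetoxy carbon), via bromomagnesium propargylic alkoxide 10 (not isolated)
Conditions: THF, −20 to 0 °C; then Ac2O, 0 °C to rt
Reagents that add atoms: acetic anhydride, CC(=O)OC(C)=O
Why: Grignard 1,2-addition to the aldehyde and in-flask O-acetylation; the new carbinol centre need not be controlled because step 6 passes through a planar copper allenylidene.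

Step 6
Reactants: 11 propargylic acetate (epimer mixture); 5 3-(benzyloxy)phenol
Product: 12 1,2-bis(benzyloxy)-4-{(1S)-1-[3-(benzyloxy)phenoxy]prop-2-yn-1-yl}-5-{(3R)-3-[3-(benzyloxy)phenoxy]-3-[4-(benzyloxy)phenyl]prop-1-yn-1-yl}benzene
Conditions: CuOTf·0.5C6H6 (5 mol %), (R,R)-Ph-pybox (10 mol %), i-Pr2NEt, PhCF3, 0 °C
Reagents that add atoms: none
Why: Second copper-catalysed enantioselective propargylic etherification; only the terminal alkyne can form the copper acetylide and allenylidene, both epimers of 11 converge on it, and the same ligand antipode as in step 2 sets C2 of the lower unit under catalyst control.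

Step 7
Reactants: 12 bis(propargyl ether)
Product: 14 (2S)-7-(benzyloxy)-4-{4,5-bis(benzyloxy)-2-[(2S)-7-(benzyloxy)-2H-chromen-2-yl]phenyl}-2-[4-(benzyloxy)phenyl]-2H-chromene, via lower-ring mono-chromene 13 (not isolated)
Conditions: Ph3PAuNTf2 (5 mol %), CH2Cl2 (0.02 M), 0 °C to rt, dark
Reagents that add atoms: none
Why: The cationic monovalent gold complex binds each alkyne, the tethered 3-benzyloxyphenoxy ring attacks the activated carbon anti to gold in a Friedel–Crafts sense, and rearomatisation with protodeauration releases the 2H-chromene, so that the terminal alkyne carbon of 12 becomes C4 of the lower unit bonded to C4a and the alkyne carbon on ring E becomes C4 of the upper unit bonded to its C4a. The closest known reaction is the gold-catalysed intramolecular hydroarylation of aryl propargyl ethers to 2H-chromenes, known for terminal and for aryl-substituted alkynes. Both pyran rings close in the 6-endo-dig mode. No stereocentre is formed; the two C2 centres from steps 2 and 6 are carried through because neither the C2–O1 nor the C2–C3 bond is broken, provided that acid, heat and light, which would open the chromenes to ortho-quinone methides, are kept away. The step needs attack on each ring A at the carbon para to the benzyloxy group and not at the carbon between the two oxygens, which the para donor and the peri clash of a 5-benzyloxy group with the C4 substituent should secure, and 6-endo over 5-exo attack, which the short O–C2 tether and, in the upper ring, the cation-stabilising ring E on C4 should secure. It also needs each alkyne to be taken by its own arene and not by the other alkyne or by the benzylic ether oxygen, for which the six-membered transition states onto the electron-rich arenes, high dilution and low temperature are relied on.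

Step 8
Reactants: 14 bis-chromene
Product: 16 (2R,3S,4R)-7-(benzyloxy)-4-{4,5-bis(benzyloxy)-2-[(2R,3S)-7-(benzyloxy)-3-hydroxychroman-2-yl]phenyl}-2-[4-(benzyloxy)phenyl]chroman-3-ol, via bis(alkylborane) 15 (not isolated)
Conditions: BH3·THF (6 equiv), THF, 0 °C to rt; then 3 M NaOH, 30% H2O2, 0 °C to rt
Reagents that add atoms: hydrogen peroxide, OO
Why: Hydroboration–oxidation: borane adds H and B syn to each chromene double bond from the face away from its C2 aryl group with boron on C3 (β to ring A, and in the upper ring the only alkene carbon that bears hydrogen), and oxidation with retention gives the 2,3-trans alcohols in both units and, in the upper unit, the C4 hydrogen cis to the C3 oxygen, that is the 3,4-trans aryl group, so that three stereocentres are relayed from the two C2 centres.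

Step 9
Reactants: 16 penta-O-benzyl ether
Product: 17 (2R,3S,4R)-4-{2-[(2R,3S)-3,7-dihydroxychroman-2-yl]-4,5-dihydroxyphenyl}-2-(4-hydroxyphenyl)chromane-3,7-diol
Conditions: H2 (1 atm), Pd(OH)2/C, THF–MeOH, rt
Reagents that add atoms: none
Why: Hydrogenolysis of the five aryl benzyl ethers; under neutral conditions at 1 atm the cyclic C2–O1 benzylic ethers and the C4 diarylmethine should not be cleaved, as in the usual last step of catechin syntheses, and no stereocentre is touched.

Compound list
1 | 4-(benzyloxy)benzaldehyde | O=Cc1ccc(OCc2ccccc2)cc1 | starting material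
2 | ethynylmagnesium bromide (THF solution) | C#C[Mg]Br | starting material
3 | bromomagnesium 1-[4-(benzyloxy)phenyl]prop-2-yn-1-olate, racemic | C#CC(O[Mg]Br)c1ccc(OCc2ccccc2)cc1 | intermediate
4 | rac-1-[4-(benzyloxy)phenyl]prop-2-yn-1-yl acetate | C#CC(OC(C)=O)c1ccc(OCc2ccccc2)cc1 | intermediate
5 | 3-(benzyloxy)phenol | Oc1cccc(OCc2ccccc2)c1 | starting material
6 | (S)-1-(benzyloxy)-3-({1-[4-(benzyloxy)phenyl]prop-2-yn-1-yl}oxy)benzene | C#C[C@H](Oc1cccc(OCc2ccccc2)c1)c1ccc(OCc2ccccc2)cc1 | intermediate
7 | 3,4-bis(benzyloxy)benzaldehyde | O=Cc1ccc(OCc2ccccc2)c(OCc2ccccc2)c1 | starting material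
8 | 4,5-bis(benzyloxy)-2-bromobenzaldehyde | O=Cc1cc(OCc2ccccc2)c(OCc2ccccc2)cc1Br | intermediate
9 | 4,5-bis(benzyloxy)-2-{(3R)-3-[3-(benzyloxy)phenoxy]-3-[4-(benzyloxy)phenyl]prop-1-yn-1-yl}benzaldehyde (same spatial arrangement as in 6) | O=Cc1cc(OCc2ccccc2)c(OCc2ccccc2)cc1C#C[C@H](Oc1cccc(OCc2ccccc2)c1)c1ccc(OCc2ccccc2)cc1 | intermediate
10 | bromomagnesium alkoxide from addition of 2 to the formyl group of 9, both epimers at the new carbinol carbon | C#CC(O[Mg]Br)c1cc(OCc2ccccc2)c(OCc2ccccc2)cc1C#C[C@H](Oc1cccc(OCc2ccccc2)c1)c1ccc(OCc2ccccc2)cc1 | intermediate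
11 | 1-(4,5-bis(benzyloxy)-2-{(3R)-3-[3-(benzyloxy)phenoxy]-3-[4-(benzyloxy)phenyl]prop-1-yn-1-yl}phenyl)prop-2-yn-1-yl acetate, both epimers at the acetoxy carbon | C#CC(OC(C)=O)c1cc(OCc2ccccc2)c(OCc2ccccc2)cc1C#C[C@H](Oc1cccc(OCc2ccccc2)c1)c1ccc(OCc2ccccc2)cc1 | intermediate
12 | 1,2-bis(benzyloxy)-4-{(1S)-1-[3-(benzyloxy)phenoxy]prop-2-yn-1-yl}-5-{(3R)-3-[3-(benzyloxy)phenoxy]-3-[4-(benzyloxy)phenyl]prop-1-yn-1-yl}benzene | C#C[C@H](Oc1cccc(OCc2ccccc2)c1)c1cc(OCc2ccccc2)c(OCc2ccccc2)cc1C#C[C@H](Oc1cccc(OCc2ccccc2)c1)c1ccc(OCc2ccccc2)cc1 | intermediate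
13 | (2S)-7-(benzyloxy)-2-(4,5-bis(benzyloxy)-2-{(3R)-3-[3-(benzyloxy)phenoxy]-3-[4-(benzyloxy)phenyl]prop-1-yn-1-yl}phenyl)-2H-chromene (lower ring closed, upper alkyne intact) | c1ccccc1COc1ccc([C@@H](Oc2cccc(OCc3ccccc3)c2)C#Cc2cc(OCc3ccccc3)c(OCc3ccccc3)cc2[C@H]2Oc3cc(OCc4ccccc4)ccc3C=C2)cc1 | intermediate
14 | (2S)-7-(benzyloxy)-4-{4,5-bis(benzyloxy)-2-[(2S)-7-(benzyloxy)-2H-chromen-2-yl]phenyl}-2-[4-(benzyloxy)phenyl]-2H-chromene | c1ccccc1COc1ccc([C@H]2Oc3cc(OCc4ccccc4)ccc3C(c3cc(OCc4ccccc4)c(OCc4ccccc4)cc3[C@H]3Oc4cc(OCc5ccccc5)ccc4C=C3)=C2)cc1 | intermediate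
15 | bis(alkylborane) from 14: a BH2 group on C3 of each chroman, trans to the C2 aryl group; in the upper ring the C4 hydrogen is cis to boron | c1ccccc1COc1ccc([C@H]2Oc3cc(OCc4ccccc4)ccc3[C@@H](c3cc(OCc4ccccc4)c(OCc4ccccc4)cc3[C@H]3Oc4cc(OCc5ccccc5)ccc4C[C@@H]3B)[C@@H]2B)cc1 | intermediate
16 | (2R,3S,4R)-7-(benzyloxy)-4-{4,5-bis(benzyloxy)-2-[(2R,3S)-7-(benzyloxy)-3-hydroxychroman-2-yl]phenyl}-2-[4-(benzyloxy)phenyl]chroman-3-ol | c1ccccc1COc1ccc([C@H]2Oc3cc(OCc4ccccc4)ccc3[C@@H](c3cc(OCc4ccccc4)c(OCc4ccccc4)cc3[C@H]3Oc4cc(OCc5ccccc5)ccc4C[C@@H]3O)[C@@H]2O)cc1 | intermediate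
17 | (2R,3S,4R)-4-{2-[(2R,3S)-3,7-dihydroxychroman-2-yl]-4,5-dihydroxyphenyl}-2-(4-hydroxyphenyl)chromane-3,7-diol (both units 2,3-trans, upper unit 3,4-trans) | Oc1ccc([C@H]2Oc3cc(O)ccc3[C@@H](c3cc(O)c(O)cc3[C@H]3Oc4cc(O)ccc4C[C@@H]3O)[C@@H]2O)cc1 | target

Total steps: 9. Longest linear sequence: 8 steps (1 → 4 → 6 → 9 → 11 → 12 → 14 → 16 → 17; steps 1, 2, 4, 5, 6, 7, 8, 9).

Steps most likely to fail

Step 7 (key step). What may go wrong: the two alkynes of 12 engage each other under gold before each is attacked by its own ring A. This could be cycloisomerisation of the 1,6-diyne, or addition of the terminal alkyne as a gold acetylide to the activated aryl alkyne. Fallback: the two closures are separated, and the lower pyran ring is closed while ring E still carries bromine in place of the second alkyne. The fallback sets out from 8. Ethynylmagnesium bromide 2 and then Ac2O should give, through the bromomagnesium alkoxide F1, the racemic 1-[4,5-bis(benzyloxy)-2-bromophenyl]prop-2-yn-1-yl acetate F2. The copper–pybox etherification with 5 (conditions of step 2) should give the (S)-propargyl ether F3. Ph3PAuNTf2 in CH2Cl2 then closes the C4–C4a bond of this mono-alkyne to the (S)-2-(2-bromoaryl)-7-benzyloxy-2H-chromene F4. Sonogashira coupling of F4 with 6 (Pd(PhCN)2Cl2, P(t-Bu)3, CuI, i-Pr2NH, dioxane, rt to 50 °C) gives 13, now isolated, where the route is rejoined. A second gold-catalysed hydroarylation of its only alkyne leads on to 14.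

Step 6. What may go wrong: alkylation of the electron-rich phenol 5 on carbon (para to the hydroxyl group) by the copper allenylidene instead of on oxygen, and erosion of catalyst control by the ortho-alkynyl group. Fallback: the C2–O1 bond is made by SN2 inversion of an enantioenriched carbinol. The fallback sets out from 9. Zinc-mediated asymmetric alkynylation (Me2Zn, (R,R)-ProPhenol or its antipode as the sense of addition requires, trimethylsilylacetylene, toluene, 0 °C) should give the silylated propargylic alcohol F5, whose carbinol centre is the spatial opposite of the ether centre wanted. Mitsunobu reaction with 5 (PPh3, DIAD, toluene, 0 °C) inverts it to the silylated bis(propargyl ether) F6. K2CO3 in MeOH removes the silyl group and returns to the route at 12.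

Step 8. What may go wrong: incomplete regiocontrol at the lower, styrene-type double bond (boron on benzylic C4) under the excess of borane and the time that the hindered upper double bond demands. Fallback: the two double bonds are addressed by different mechanisms. The fallback sets out from 14. Copper-catalysed protoboration (CuCl, Xantphos, NaOt-Bu, B2pin2, MeOH, THF, rt) should take only the disubstituted lower double bond, borylcupration placing copper on benzylic C4 and boron on C3 anti to the C2 aryl group, to give the mono-boronate F7. BH3·THF then adds to the remaining upper double bond to give the borane–boronate F8 (not isolated). NaOH/H2O2 oxidises both C–B bonds and returns to the route at 16.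

Further compounds
F1 | step 7 | bromomagnesium 1-[4,5-bis(benzyloxy)-2-bromophenyl]prop-2-yn-1-olate, racemic | C#CC(O[Mg]Br)c1cc(OCc2ccccc2)c(OCc2ccccc2)cc1Br
F2 | step 7 | rac-1-[4,5-bis(benzyloxy)-2-bromophenyl]prop-2-yn-1-yl acetate | C#CC(OC(C)=O)c1cc(OCc2ccccc2)c(OCc2ccccc2)cc1Br
F3 | step 7 | (S)-1,2-bis(benzyloxy)-4-bromo-5-{1-[3-(benzyloxy)phenoxy]prop-2-yn-1-yl}benzene | C#C[C@H](Oc1cccc(OCc2ccccc2)c1)c1cc(OCc2ccccc2)c(OCc2ccccc2)cc1Br
F4 | step 7 | (2S)-7-(benzyloxy)-2-[4,5-bis(benzyloxy)-2-bromophenyl]-2H-chromene | Brc1cc(OCc2ccccc2)c(OCc2ccccc2)cc1[C@H]1Oc2cc(OCc3ccccc3)ccc2C=C1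
F5 | step 6 | (1S)-1-(4,5-bis(benzyloxy)-2-{(3R)-3-[3-(benzyloxy)phenoxy]-3-[4-(benzyloxy)phenyl]prop-1-yn-1-yl}phenyl)-3-(trimethylsilyl)prop-2-yn-1-ol | C[Si](C)(C)C#C[C@@H](O)c1cc(OCc2ccccc2)c(OCc2ccccc2)cc1C#C[C@H](Oc1cccc(OCc2ccccc2)c1)c1ccc(OCc2ccccc2)cc1
F6 | step 6 | C-trimethylsilyl derivative of 12 (silyl group on the terminal alkyne carbon, ether centres as in 12) | C[Si](C)(C)C#C[C@H](Oc1cccc(OCc2ccccc2)c1)c1cc(OCc2ccccc2)c(OCc2ccccc2)cc1C#C[C@H](Oc1cccc(OCc2ccccc2)c1)c1ccc(OCc2ccccc2)cc1
F7 | step 8 | mono-boronate of 14: pinacolboryl group on C3 of the lower chroman, trans to the C2 aryl group, upper chromene intact | c1ccccc1COc1ccc([C@H]2Oc3cc(OCc4ccccc4)ccc3C(c3cc(OCc4ccccc4)c(OCc4ccccc4)cc3[C@H]3Oc4cc(OCc5ccccc5)ccc4C[C@@H]3B3OC(C)(C)C(C)(C)O3)=C2)cc1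
F8 | step 8 | borane–boronate: F7 with a BH2 group on C3 of the upper chroman, trans to the C2 aryl group and cis to the C4 hydrogen | c1ccccc1COc1ccc([C@H]2Oc3cc(OCc4ccccc4)ccc3[C@@H](c3cc(OCc4ccccc4)c(OCc4ccccc4)cc3[C@H]3Oc4cc(OCc5ccccc5)ccc4C[C@@H]3B3OC(C)(C)C(C)(C)O3)[C@@H]2B)cc1
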